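**Retrosynthetic overview**
1. Target ⇐ fully protected biflavone: one BCl3 treatment frees five phenols (three OBn, one OiPr, the chelated 5-OMe); the 7-OMe stays.
2. Protected biflavone ⇐ Suzuki union at the 3'–8'' biaryl bond of 8-iodo-tri-O-benzylapigenin and a 3'-bromo-5,7-dimethoxy-6-methylflavone.
3. Key disconnection: the two C–O bonds (C8a–O1 and O1–C2) of the pyranone of that bromoflavone, made on a chalcone with no ring-A phenol by carbonyl-directed C–H oxygenation, oxa-Michael closure and dehydrogenation; the single ortho C–H fixes the 5-oxy/6-methyl/7-methoxy pattern.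
4. Chalcone ⇐ Claisen–Schmidt condensation of 2',4'-dimethoxy-3'-methylacetophenone with 3-bromo-4-isopropoxybenzaldehyde.
5. Ring order: the apigenin pyranone is bought with apigenin; the second pyranone is closed in the key step; the biaryl bond is made last, then deprotection.

Assumption: the target SMILES has no stereocentre and no descriptor for the 3'–8'' axis (treated as not configurationally fixed), so no stereocontrol is needed; apigenin, 2',4'-dimethoxy-3'-methylacetophenone and 3-bromo-4-isopropoxybenzaldehyde are taken as catalogue compounds.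

**Step 1**
Reactants: 1 apigenin (5,7-dihydroxy-2-(4-hydroxyphenyl)-4H-chromen-4-one)
Product: 2 tri-O-benzylapigenin (5,7-bis(benzyloxy)-2-[4-(benzyloxy)phenyl]-4H-chromen-4-one)
Conditions: BnBr (4.5 equiv), Cs2CO3 (5 equiv), nBu4NI (10 mol %), DMF, 80 °C
Reagents that add atoms: benzyl bromide, BrCc1ccccc1
Why: Williamson ether synthesis on all three phenoxides; the caesium phenoxide in hot DMF also alkylates the chelated 5-OH, which must be capped so that the next step goes to C8 and not C6.

**Step 2**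
Reactants: 2 tri-O-benzylapigenin
Product: 3 iodide 5,7-bis(benzyloxy)-2-[4-(benzyloxy)phenyl]-8-iodo-4H-chromen-4-one
Conditions: NIS (1.1 equiv), CF3CO2H (10 mol %), MeCN/CH2Cl2, 0 °C to rt
Reagents that add atoms: N-iodosuccinimide, O=C1CCC(=O)N1I
Why: electrophilic aromatic iodination of the phloroglucinol-type ring A, which for 5,7-dialkoxyflavones is known to go to C8, while the less activated ring B and C3 are not touched.

**Step 3**
Reactants: 4 ketone 1-(2,4-dimethoxy-3-methylphenyl)ethanone; 5 aldehyde 3-bromo-4-isopropoxybenzaldehyde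
Product: 6 chalcone (E)-3-(3-bromo-4-isopropoxyphenyl)-1-(2,4-dimethoxy-3-methylphenyl)prop-2-en-1-one
Conditions: KOH (50% aq.), EtOH, rt
Reagents that add atoms: none
Why: Claisen–Schmidt condensation of a methyl ketone with a non-enolisable aldehyde, with E1cB dehydration giving the E-enone; the ring-B phenol is carried as an isopropyl ether because, unlike a benzyl ether, it should survive the hot acidic oxidation of the next step.

**Step 4**
Reactants: 6 chalcone
Product: 10 bromoflavone 2-(3-bromo-4-isopropoxyphenyl)-5,7-dimethoxy-6-methyl-4H-chromen-4-one, via aryl trifluoroacetate 7 (not isolated), via hydroxychalcone 8 (not isolated), via flavanone 9 (not isolated)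
Conditions: Pd(O2CCF3)2 (10 mol %), K2S2O8 (1.5 equiv), CF3CO2H/(CF3CO)2O 9:1, 50 °C; then H2O, AcOH, DMSO (20 mol %), O2 (1 atm), 80 °C
Reagents that add atoms: trifluoroacetic acid, OC(=O)C(F)(F)F (one oxygen becomes O1 of 10; the CF3CO group is present only in 7)
Why: Proposed new method: the enone carbonyl of 6 directs cyclopalladation by divalent palladium to C6', the only ortho C–H of ring A (the other ortho position carries OMe), persulfate oxidises the palladacycle to tetravalent palladium and C–O reductive elimination gives trifluoroacetate 7; added water frees phenol 8, which closes in the hot acid by 6-endo oxa-Michael addition to flavanone 9, and the same palladium, now with DMSO under O2, dehydrogenates 9 through its palladium enolate and β-hydride elimination to 10, so both C–O bonds of the pyranone are made in one flask and the 5-OMe/6-Me/7-OMe pattern follows from the position of the single C–H; the closest known reactions are the palladium-catalysed ketone-directed ortho-C–H hydroxylation of simple aryl ketones with K2S2O8 in CF3CO2H and the Pd(O2CCF3)2/DMSO/O2 dehydrogenation of flavanones, neither shown on a chalcone or merged into an annulation; the stereocentre of 9 is racemic and is erased in 10.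

**Step 5**
Reactants: 10 bromoflavone; 3 iodide
Product: 12 protected biflavone 5,7-bis(benzyloxy)-2-[4-(benzyloxy)phenyl]-8-[5-(5,7-dimethoxy-6-methyl-4-oxo-4H-chromen-2-yl)-2-isopropoxyphenyl]-4H-chromen-4-one, via pinacol boronate 11 (not isolated)
Conditions: B2pin2 (1.2 equiv), KOAc (3 equiv), Pd(dppf)Cl2 (5 mol %), dioxane, 90 °C; then 3, K3PO4 (aq., 3 equiv), Pd(OAc)2 (5 mol %), SPhos (10 mol %), 90 °C
Reagents that add atoms: bis(pinacolato)diboron, CC1(C)OB(OC1(C)C)B1OC(C)(C)C(C)(C)O1 (supplies the Bpin group of 11; none of its atoms remains in 12)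
Why: Miyaura borylation of the aryl bromide followed in the same flask by Suzuki–Miyaura coupling (zerovalent palladium inserts into the C–I bond of 3); joining an 8-iodo-5,7-dialkoxyflavone to a 3'-boronated flavone is the established way to the amentoflavone skeleton, SPhos copes with the three ortho substituents, and the new axis has no fixed configuration.

**Step 6**
Reactants: 12 protected biflavone
Product: 13 target 8-[5-(5-hydroxy-7-methoxy-6-methyl-4-oxo-4H-chromen-2-yl)-2-hydroxyphenyl]-5,7-dihydroxy-2-(4-hydroxyphenyl)-4H-chromen-4-one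
Conditions: BCl3 (12 equiv), C6HMe5 (10 equiv), CH2Cl2, −78 °C to rt; then MeOH, H2O
Reagents that add atoms: none
Why: Lewis-acid ether cleavage in which BCl3 removes the benzyl ethers at low temperature (pentamethylbenzene traps the benzyl cation) and, on warming, the isopropyl ether and the 5-OMe through its chelate with the C4 carbonyl, while the unchelated 7-OMe with only one ortho substituent is stable to BCl3 at room temperature.

**Compound list**
1 | apigenin | O=c1cc(-c2ccc(O)cc2)oc2cc(O)cc(O)c12 | starting material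
2 | tri-O-benzylapigenin, 5,7-bis(benzyloxy)-2-[4-(benzyloxy)phenyl]-4H-chromen-4-one | O=c1cc(-c2ccc(OCc3ccccc3)cc2)oc2cc(OCc3ccccc3)cc(OCc3ccccc3)c12 | intermediate
3 | 5,7-bis(benzyloxy)-2-[4-(benzyloxy)phenyl]-8-iodo-4H-chromen-4-one | O=c1cc(-c2ccc(OCc3ccccc3)cc2)oc2c(I)c(OCc3ccccc3)cc(OCc3ccccc3)c12 | intermediate
4 | 1-(2,4-dimethoxy-3-methylphenyl)ethanone | CC(=O)c1ccc(OC)c(C)c1OC | starting material
5 | 3-bromo-4-isopropoxybenzaldehyde | O=Cc1ccc(OC(C)C)c(Br)c1 | starting material
6 | (E)-3-(3-bromo-4-isopropoxyphenyl)-1-(2,4-dimethoxy-3-methylphenyl)prop-2-en-1-one | COc1ccc(C(=O)/C=C/c2ccc(OC(C)C)c(Br)c2)c(OC)c1C | intermediate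
7 | (E)-2-[3-(3-bromo-4-isopropoxyphenyl)acryloyl]-3,5-dimethoxy-4-methylphenyl trifluoroacetate (formed in the flask, not isolated) | COc1cc(OC(=O)C(F)(F)F)c(C(=O)/C=C/c2ccc(OC(C)C)c(Br)c2)c(OC)c1C | intermediate
8 | (E)-3-(3-bromo-4-isopropoxyphenyl)-1-(6-hydroxy-2,4-dimethoxy-3-methylphenyl)prop-2-en-1-one (formed in the flask, not isolated) | COc1cc(O)c(C(=O)/C=C/c2ccc(OC(C)C)c(Br)c2)c(OC)c1C | intermediate
9 | racemic 2-(3-bromo-4-isopropoxyphenyl)-5,7-dimethoxy-6-methylchroman-4-one (formed in the flask, not isolated) | COc1cc2OC(c3ccc(OC(C)C)c(Br)c3)CC(=O)c2c(OC)c1C | intermediate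
10 | 2-(3-bromo-4-isopropoxyphenyl)-5,7-dimethoxy-6-methyl-4H-chromen-4-one | COc1cc2oc(-c3ccc(OC(C)C)c(Br)c3)cc(=O)c2c(OC)c1C | intermediate
11 | 2-[4-isopropoxy-3-(4,4,5,5-tetramethyl-1,3,2-dioxaborolan-2-yl)phenyl]-5,7-dimethoxy-6-methyl-4H-chromen-4-one (formed in the flask, not isolated) | COc1cc2oc(-c3ccc(OC(C)C)c(B4OC(C)(C)C(C)(C)O4)c3)cc(=O)c2c(OC)c1C | intermediate
12 | 5,7-bis(benzyloxy)-2-[4-(benzyloxy)phenyl]-8-[5-(5,7-dimethoxy-6-methyl-4-oxo-4H-chromen-2-yl)-2-isopropoxyphenyl]-4H-chromen-4-one | COc1cc2oc(-c3ccc(OC(C)C)c(-c4c(OCc5ccccc5)cc(OCc5ccccc5)c5c(=O)cc(-c6ccc(OCc7ccccc7)cc6)oc45)c3)cc(=O)c2c(OC)c1C | intermediate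
13 | 8-[5-(5-hydroxy-7-methoxy-6-methyl-4-oxo-4H-chromen-2-yl)-2-hydroxyphenyl]-5,7-dihydroxy-2-(4-hydroxyphenyl)-4H-chromen-4-one (6-methyl-7-O-methylamentoflavone) | COc1cc2oc(-c3ccc(O)c(-c4c(O)cc(O)c5c(=O)cc(-c6ccc(O)cc6)oc45)c3)cc(=O)c2c(O)c1C | target

**Total step count:** 6. **Longest linear sequence:** 4 (steps 3, 4, 5, 6; the apigenin branch, steps 1, 2, 5, 6, is equally long).

**Three steps most likely to fail**

Step 4 (the proposed annulation). The risks are non-directed palladation or oxidation at C5' of ring A (ortho and para to the two OMe groups) or on ring B, acid-mediated side reactions of the enone (Nazarov-type closure to an indanone, oxygenation at the β-carbon), and a stalled dehydrogenation of 9. The fallback uses known chemistry only, sets out from aldehyde 5 and returns at bromoflavone 10; the ring oxygen is placed on ring A before the chalcone is made. Purchased 2,6-dimethoxytoluene (COc1cccc(OC)c1C) is borylated at its one unhindered C–H ([Ir(OMe)(cod)]2, 4,4'-di-tert-butyl-2,2'-bipyridine, B2pin2, THF, 80 °C) to 2-(3,5-dimethoxy-4-methylphenyl)-4,4,5,5-tetramethyl-1,3,2-dioxaborolane F1. This is oxidised without isolation (NaOH, H2O2) to 3,5-dimethoxy-4-methylphenol F2. Because F2 is symmetric, Fries-type ortho-acetylation (Ac2O, BF3·OEt2, 80 °C) can give only 1-(6-hydroxy-2,4-dimethoxy-3-methylphenyl)ethanone F3. Claisen–Schmidt condensation of F3 with 5 (KOH, EtOH) gives hydroxychalcone 8, now isolated, and I2 (10 mol %) in DMSO at 120 °C closes and dehydrogenates it to 10.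

Step 5 (borylation and hindered Suzuki coupling in one flask). The risks are protodeboronation or homocoupling of the flavone boronate 11 and slow coupling at a biaryl bond with three ortho substituents. The fallback sets out from iodide 3 and aldehyde 5 and returns at 12; the biaryl bond is made on a small fragment and the pyranone is closed afterwards. Aldehyde 5 is borylated (B2pin2, KOAc, Pd(dppf)Cl2, dioxane, 90 °C) to 4-isopropoxy-3-(4,4,5,5-tetramethyl-1,3,2-dioxaborolan-2-yl)benzaldehyde F4, which is isolated and purified. Coupling with 3 (Pd(OAc)2, SPhos, K3PO4, toluene/H2O, 90 °C) gives 3-[5,7-bis(benzyloxy)-2-(4-benzyloxyphenyl)-4-oxo-4H-chromen-8-yl]-4-isopropoxybenzaldehyde F5. Claisen–Schmidt condensation of F5 with 1-(6-hydroxy-2,4-dimethoxy-3-methylphenyl)ethanone F3 (Ba(OH)2, EtOH/THF, rt) gives (E)-1-(6-hydroxy-2,4-dimethoxy-3-methylphenyl)-3-{3-[5,7-bis(benzyloxy)-2-(4-benzyloxyphenyl)-4-oxo-4H-chromen-8-yl]-4-isopropoxyphenyl}prop-2-en-1-one F6. I2 (10 mol %) in DMSO at 120 °C then gives 12.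

Step 6 (five ether cleavages at once). The risks are incomplete loss of the isopropyl group, attack on the 7-OMe on prolonged warming, C-benzylation of the phloroglucinol ring and poorly soluble boron chelates. The fallback sets out from 12 and returns at 13 by two orthogonal stages instead of one global Lewis-acid event. Transfer hydrogenolysis (Pd(OH)2 on carbon, cyclohexa-1,4-diene, EtOAc/EtOH, rt) removes only the benzyl groups and gives 8-[5-(5,7-dimethoxy-6-methyl-4-oxo-4H-chromen-2-yl)-2-isopropoxyphenyl]-5,7-dihydroxy-2-(4-hydroxyphenyl)-4H-chromen-4-one F7. AlCl3 in MeCN (rt to 50 °C) then cleaves the isopropyl ether and the chelated 5-OMe, leaving the 7-OMe, to give 13.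

**Further compounds**
F1 | step 4 | 2-(3,5-dimethoxy-4-methylphenyl)-4,4,5,5-tetramethyl-1,3,2-dioxaborolane | COc1cc(B2OC(C)(C)C(C)(C)O2)cc(OC)c1C
F2 | step 4 | 3,5-dimethoxy-4-methylphenol | COc1cc(O)cc(OC)c1C
F3 | step 4 | 1-(6-hydroxy-2,4-dimethoxy-3-methylphenyl)ethanone | CC(=O)c1c(O)cc(OC)c(C)c1OC
F4 | step 5 | 4-isopropoxy-3-(4,4,5,5-tetramethyl-1,3,2-dioxaborolan-2-yl)benzaldehyde | O=Cc1ccc(OC(C)C)c(B2OC(C)(C)C(C)(C)O2)c1
F5 | step 5 | 3-[5,7-bis(benzyloxy)-2-(4-benzyloxyphenyl)-4-oxo-4H-chromen-8-yl]-4-isopropoxybenzaldehyde | O=Cc1ccc(OC(C)C)c(-c2c(OCc3ccccc3)cc(OCc3ccccc3)c3c(=O)cc(-c4ccc(OCc5ccccc5)cc4)oc23)c1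
F6 | step 5 | (E)-1-(6-hydroxy-2,4-dimethoxy-3-methylphenyl)-3-{3-[5,7-bis(benzyloxy)-2-(4-benzyloxyphenyl)-4-oxo-4H-chromen-8-yl]-4-isopropoxyphenyl}prop-2-en-1-one | COc1cc(O)c(C(=O)/C=C/c2ccc(OC(C)C)c(-c3c(OCc4ccccc4)cc(OCc4ccccc4)c4c(=O)cc(-c5ccc(OCc6ccccc6)cc5)oc34)c2)c(OC)c1C
F7 | step 6 | 8-[5-(5,7-dimethoxy-6-methyl-4-oxo-4H-chromen-2-yl)-2-isopropoxyphenyl]-5,7-dihydroxy-2-(4-hydroxyphenyl)-4H-chromen-4-one | COc1cc2oc(-c3ccc(OC(C)C)c(-c4c(O)cc(O)c5c(=O)cc(-c6ccc(O)cc6)oc45)c3)cc(=O)c2c(OC)c1C
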